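**Assumption (remark on the chemistry):** 2-bromo-1-chloro-3-methoxybenzene (1) and 4-(2-bromoethyl)phenol (10) are treated as catalogue compounds. The target has no stereocentre and no E/Z-isomeric double bond, so no stereodescriptor is needed.

## The problem

- Target 17 is an achiral bibenzyl acid. Ring A is a hexasubstituted benzene (C1 CO2H, C2 OMe, C3 prenyl, C4 OH, C5 prenyl, C6 CH2CH2–ring B), and ring B is a 4-hydroxyphenyl group on a two-carbon chain.
- There are no stereocentres, so nothing has to be set or relayed. The task is purely regiochemical: six contiguous substituents must be placed without ambiguity.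
- The two ring-A oxygens must be told apart, as a methyl ether at C2 and a free phenol at C4.
- The C1 acid sits between the methoxy group and the arylethyl chain. An ester at this position would resist saponification, so the acid is best introduced free.
- The prenyl groups flank the C4 phenol. Acid closes them to chromans, and electrophilic halogen or dehydrogenating oxidants attack their trisubstituted olefins. Halogenation and any change of oxidation level therefore have to come before the prenyl groups, and the end game should avoid acid.
- The enabling feature is the triad C2(OMe)–C1(CO2H)–C6(CH2R). A carbon electrophile next to the methoxy group and a carbon nucleophile one position further is what results from adding an organometallic across the C1–C6 triple bond of a 3-methoxybenzyne and trapping the ortho-methoxy aryl anion.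
- Because every other position of ring A is substituted, a C1/C6 dihalide can give only one aryne.

## Retrosynthesis

**17 from 16 (two O–Si bonds).** Both phenols are masked as tert-butyldimethylsilyl ethers. Acetal protection would need acid at the end, in the presence of a 2,6-diprenylphenol that cyclises to a chroman. Silyl ethers survive n-BuLi at −78 °C and Grignard reagents, and one fluoride treatment removes both. The forward step must cleave a silyl ether flanked by two prenyl groups, which fluoride attack at silicon should manage.

**16 from 9 and 12 (C6–CH2 and C1–CO2H).** Both carbon substituents are removed at once by an aryne disconnection. Bromine–lithium exchange on 9 gives aryllithium 13, loss of chloride gives aryne 14, Grignard reagent 12 adds at C6 to give arylmagnesium 15, and carbon dioxide is captured at C1. The neighbouring cuts are weaker: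
- a cross-coupling at C6 of a preformed benzoate makes only one bond, at a doubly ortho-substituted carbon, and leaves an ester to cleave;
- carboxylation of a preformed 2-alkylaryl metal needs the arylethyl group installed first by a separate step.

Compound 9 has no ring hydrogen and carries only a bromide, a chloride and spectator groups, so it is much simpler than 16. The forward reaction must add 12 regioselectively at C6 despite the C5 prenyl group.

**12 from 11 from 10 (C–Mg, O–Si).** The Grignard reagent comes from the silyl ether 11 by magnesium insertion. Compound 11 is one silylation away from 10, which already has the bromide in place.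

**9 from 8 from 7 (the two olefin termini, then O–Si).** The prenyl groups are written as allyl groups extended by cross-metathesis with 2-methyl-2-butene. Direct ortho-prenylation is less attractive: a dimethylallyl ether Claisen route needs three operations per prenyl group, and phenoxide C-prenylation is poorly selective. Allyl groups come from the most reliable aromatic Claisen rearrangement, and one metathesis converts both. Silylating 7 first means that no free ortho-prenylphenol is ever handled. The forward metathesis must convert two hindered but terminal olefins without migration of the double bond.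

**7 from 6, 5, 4 and 3 (C3–CH2 and C5–CH2).** Two rounds of O-allylation and [3,3] rearrangement place the allyl groups on both carbons ortho to the phenol. The para position is blocked by bromine, so only ortho migration is possible. The regiochemistry of the first rearrangement is immaterial, since the second round fills whichever ortho position is left.

**3 from 1 via 2 (C4–O).** Bromine has to be on the ring before any olefin, because electrophilic bromination would attack allyl or prenyl groups. Brominating 3-chloro-5-methoxyphenol (F5, kept as a fallback) could give ortho and para isomers. Instead the Br/Cl/OMe triad is bought intact as 1, and the oxygen is introduced at the only unhindered C–H (meta to OMe and Cl) by sterically controlled C–H borylation to 2 and oxidation.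

## Roads not taken

**Alternative 1: Michael–Claisen annulation and late aromatisation.**
- Cut: C5–C6 and C2–C3, building ring A from acyclic carbon.
- Forward key step: the kinetic lithium enolate of the symmetric ketone A1 adds to alkylidene malonate A2 (C5–C6). The α′-enolate then acylates on one ester (C2–C3) to give the cyclohexane-1,3-dione ester A3, which must be dehydrogenated to the resorcylate.
- Merits: both prenyl groups are bought in a symmetric ketone, the arylethyl chain arrives with the malonate, and the ring forms in one operation. In steps to the carbon skeleton this road is shorter than the seven steps spent here on 9. The allyl ester would come off under mild conditions with zerovalent palladium, as mild as the fluoride step of the chosen plan.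
- Weak points:
  - A3 must be aromatised in the presence of two trisubstituted olefins; quinones, halogenation–elimination and palladium dehydrogenation all threaten prenyl groups or close them onto the new phenols.
  - Aromatisation frees both C2–OH and C4–OH. The C2–OH is hydrogen-bonded to the ester and flanked by a prenyl group, so alkylation favours C4, the wrong oxygen, and a protection–methylation–deprotection detour follows.
  - A2 has acidic γ-hydrogens and may be deconjugated by the enolate instead of accepting it.
- Comparison: the chosen plan fixes the methoxy/hydroxy pattern and the aromatic oxidation level from compound 1 and never exposes a prenyl group to an oxidant. It pays with a longer prelude.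

**Alternative 2: biomimetic folding of a diketo-dioxinone.**
- Cut: C1–C6, unravelling ring A to the open-chain dioxinone A4.
- Forward key step: base-mediated intramolecular aldol condensation of the dioxinone α-carbon onto the arylethyl ketone, then dehydration and enolisation, gives benzodioxinone A5 with a free C4–OH.
- Merits: ring A is formed already aromatic, with no dehydrogenation, no halogen and no cryogenic organometallic step. There is no regiochemical question in the ring-forming step, which the aryne route cannot claim.
- Weak points:
  - A4 is a tricarbonyl chain with prenyl groups on two doubly activated carbons. Installing them means two C-alkylations of β-dicarbonyl units, where O-alkylation and dialkylation compete, and A4 can also close to a pyranone.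
  - The acetonide differentiates the oxygens the wrong way round for 17. C4–OH must be protected, the dioxinone opened to an ester, the hindered and hydrogen-bonded C2–OH methylated, the doubly ortho-substituted ester cleaved and C4 deprotected.
- Comparison: the chosen plan carries the methyl ether from the start and obtains the free acid directly from CO2. It has to accept a seven-step preparation of 9 and a selectivity question in the key step.

**Alternative 3: 2-pyranone plus siloxyalkyne with loss of CO2.**
- Cut: C3–C4 and C5–C6.
- Forward key step: inverse-electron-demand [4+2] cycloaddition of pyranone A6 with siloxyalkyne A7, then expulsion of CO2 from the bridged lactone, gives the hexasubstituted benzoate A8.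
- Merits: this is the most convergent road. All six substituents are assembled in one thermal step without halogens, with regiochemistry set by the polarisation of the ynol ether. In convergency it is better than the chosen plan.
- Weak points:
  - A6 is a fully substituted diene, and its C4 methoxy group donates into the ring and lowers the electron deficiency the cycloaddition needs. The temperatures this may demand approach those at which siloxyalkynes rearrange to silyl ketenes.
  - A6 needs its own multistep synthesis, with C- versus O-alkylation questions.
  - A8 is a methyl ester between OMe and the arylethyl chain, so it needs nucleophilic dealkylation instead of saponification, and two different silyl groups must come off.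
- Comparison: the chosen plan gives the acid unprotected and uses thermal Claisen chemistry of known behaviour. It is more linear and needs low-temperature organometallic technique.

Key step: step 10

## Route

Step 1
Reactants: 1 2-bromo-1-chloro-3-methoxybenzene
Product: 3 4-bromo-3-chloro-5-methoxyphenol, via pinacol boronate 2 (not isolated)
Conditions: [Ir(OMe)(cod)]2 (1.5 mol%), 4,4'-di-tert-butyl-2,2'-bipyridine (3 mol%), B2pin2, THF, 80 °C; then Oxone (2KHSO5·KHSO4·K2SO4), acetone/H2O, rt
Reagents that add atoms: bis(pinacolato)diboron, CC1(C)OB(OC1(C)C)B1OC(C)(C)C(C)(C)O1 (boryl group of 2 only, lost again); potassium peroxymonosulfate (active part of Oxone), [K+].[O-]S(=O)(=O)OO (the phenol oxygen)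
Why: Iridium-catalysed aromatic C–H borylation is sterically controlled and should take the only C–H without an ortho neighbour (meta to OMe and Cl, para to Br); aryl bromides and chlorides are tolerated, and one-pot oxidation of the arylboronate gives the phenol.

Step 2
Reactants: 3 4-bromo-3-chloro-5-methoxyphenol
Product: 4 2-bromo-1-chloro-3-methoxy-5-(prop-2-enyloxy)benzene
Conditions: allyl bromide, K2CO3, acetone, reflux
Reagents that add atoms: allyl bromide, C=CCBr
Why: Williamson ether synthesis on an unhindered phenoxide; nothing else in 3 reacts with a mild carbonate base.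

Step 3
Reactants: 4 2-bromo-1-chloro-3-methoxy-5-(prop-2-enyloxy)benzene
Product: 5 4-bromo-3-chloro-5-methoxy-2-(prop-2-enyl)phenol
Conditions: N,N-diethylaniline, 190 °C
Reagents that add atoms: none
Why: Aromatic Claisen rearrangement; the para position is blocked by bromine, and migration toward the meta chlorine and away from the meta methoxy group is expected to favour the isomer drawn, while the other ortho isomer need not be removed because step 5 converges both on 7.

Step 4
Reactants: 5 4-bromo-3-chloro-5-methoxy-2-(prop-2-enyl)phenol
Product: 6 2-bromo-3-chloro-1-methoxy-4-(prop-2-enyl)-5-(prop-2-enyloxy)benzene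
Conditions: allyl bromide, K2CO3, DMF, 50 °C
Reagents that add atoms: allyl bromide, C=CCBr
Why: Williamson ether synthesis; one ortho substituent slows but does not prevent O-alkylation in a dipolar aprotic solvent.

Step 5
Reactants: 6 2-bromo-3-chloro-1-methoxy-4-(prop-2-enyl)-5-(prop-2-enyloxy)benzene
Product: 7 4-bromo-3-chloro-5-methoxy-2,6-di(prop-2-enyl)phenol
Conditions: N,N-diethylaniline, 190 °C
Reagents that add atoms: none
Why: Second aromatic Claisen rearrangement; only one ortho position is open and the para position carries bromine, so the allyl group can settle only between the hydroxyl and methoxy groups.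

Step 6
Reactants: 7 4-bromo-3-chloro-5-methoxy-2,6-di(prop-2-enyl)phenol
Product: 8 [4-bromo-3-chloro-5-methoxy-2,6-di(prop-2-enyl)phenoxy](tert-butyl)dimethylsilane
Conditions: TBSCl, imidazole, DMAP (cat.), DMF, 40 °C
Reagents that add atoms: tert-butyldimethylsilyl chloride, CC(C)(C)[Si](C)(C)Cl
Why: Imidazole-promoted silylation of a 2,6-dialkylphenol; the flanking groups are primary CH2 units, so the oxygen remains accessible, and the silyl ether later withstands n-BuLi and Grignard reagents.

Step 7
Reactants: 8 [4-bromo-3-chloro-5-methoxy-2,6-di(prop-2-enyl)phenoxy](tert-butyl)dimethylsilane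
Product: 9 [4-bromo-3-chloro-5-methoxy-2,6-bis(3-methylbut-2-enyl)phenoxy](tert-butyl)dimethylsilane
Conditions: second-generation Grubbs catalyst RuCl2(=CHPh)(H2IMes)(PCy3) (5 mol%), 2-methyl-2-butene/CH2Cl2, 40 °C, sealed vessel
Reagents that add atoms: 2-methyl-2-butene, CC=C(C)C
Why: Olefin cross-metathesis of terminal allylarenes with excess 2-methyl-2-butene, the standard allyl-to-prenyl conversion; the two allyl groups are meta to each other and cannot ring-close, and aryl halides and silyl ethers are inert to the catalyst.

Step 8
Reactants: 10 4-(2-bromoethyl)phenol
Product: 11 [4-(2-bromoethyl)phenoxy](tert-butyl)dimethylsilane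
Conditions: TBSCl, imidazole, CH2Cl2, 0 °C to rt
Reagents that add atoms: tert-butyldimethylsilyl chloride, CC(C)(C)[Si](C)(C)Cl
Why: Imidazole-promoted silylation of an unhindered phenol; the weak base does not trigger elimination or aryl participation at the primary bromide.

Step 9
Reactants: 11 [4-(2-bromoethyl)phenoxy](tert-butyl)dimethylsilane
Product: 12 {2-[4-(tert-butyldimethylsilyloxy)phenyl]ethyl}magnesium bromide
Conditions: Mg turnings (activated with 1,2-dibromoethane), THF, 35 °C, slow addition; used as a titrated solution
Reagents that add atoms: magnesium, [Mg]
Why: Grignard formation by magnesium insertion into a primary alkyl bromide; the aryl silyl ether is inert, and slow addition at moderate temperature limits Wurtz coupling.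

Step 10
Reactants: 9 [4-bromo-3-chloro-5-methoxy-2,6-bis(3-methylbut-2-enyl)phenoxy](tert-butyl)dimethylsilane; 12 {2-[4-(tert-butyldimethylsilyloxy)phenyl]ethyl}magnesium bromide
Product: 16 4-(tert-butyldimethylsilyloxy)-2-methoxy-3,5-bis(3-methylbut-2-enyl)-6-{2-[4-(tert-butyldimethylsilyloxy)phenyl]ethyl}benzoic acid, via aryllithium 13 (not isolated), via aryne 14 (not isolated), via arylmagnesium bromide 15 (not isolated)
Conditions: n-BuLi (1.0 equiv), THF, −78 °C; 12 (3 equiv), −78 to 45 °C; CO2 (dry gas), −20 °C to rt; cold 0.5 M HCl to pH 3
Reagents that add atoms: carbon dioxide, O=C=O; n-butyllithium, [Li]CCCC (lithium of 13 only, lost again)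
Why: Bromine–lithium exchange at C1 is faster at −78 °C than any deprotonation and gives the ortho-chloro aryllithium 13; on warming, chloride is lost across C1–C6 (from lithium or, after exchange with 12, from magnesium) to give aryne 14, the only aryne possible because ring A has no hydrogen. Excess 12 adds to the strained triple bond to form the C6–CH2 bond and arylmagnesium 15; the closest known reaction type is carbomagnesiation of 3-alkoxybenzynes with electrophilic capture of the ortho-alkoxy arylmagnesium. Dry CO2 then carboxylates 15 at C1, and a brief cold quench to pH 3 should free the acid without harming the aryl silyl ethers. No ring is closed and no stereocentre is formed. The step needs attack at C6 and not at C1: the inductively withdrawing C2 methoxy group distorts the aryne so that the distal carbon C6 is the more electrophilic, and it places the developing carbanion at C1 next to oxygen where magnesium can chelate, which is expected to outweigh the shielding by the C5 prenyl CH2. The prenyl olefins should not intercept the aryne, since an intramolecular ene or [2+2] reaction of an ortho-prenyl group would require a four-membered transition structure, and the surplus of 12 suppresses addition of 13 to 14. The carboxylic acid formed from surplus 12 and CO2 is removed by chromatography.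

Step 11
Reactants: 16 4-(tert-butyldimethylsilyloxy)-2-methoxy-3,5-bis(3-methylbut-2-enyl)-6-{2-[4-(tert-butyldimethylsilyloxy)phenyl]ethyl}benzoic acid
Product: 17 4-hydroxy-6-[2-(4-hydroxyphenyl)ethyl]-2-methoxy-3,5-bis(3-methylbut-2-enyl)benzoic acid
Conditions: TBAF (3 equiv), THF, 0 °C; cold dilute HCl to pH 3, immediate extraction
Reagents that add atoms: none
Why: Fluoride-mediated desilylation of both aryl silyl ethers (phenoxides are good leaving groups from silicon, even with two ortho substituents); the reaction medium is non-acidic, so the 2,6-diprenylphenol should not cyclise to a chroman.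

## Compound list

1 | 2-bromo-1-chloro-3-methoxybenzene | COc1cccc(Cl)c1Br | starting material
2 | 2-(4-bromo-3-chloro-5-methoxyphenyl)-4,4,5,5-tetramethyl-1,3,2-dioxaborolane | COc1cc(B2OC(C)(C)C(C)(C)O2)cc(Cl)c1Br | intermediate (not isolated)
3 | 4-bromo-3-chloro-5-methoxyphenol | COc1cc(O)cc(Cl)c1Br | intermediate
4 | 2-bromo-1-chloro-3-methoxy-5-(prop-2-enyloxy)benzene | C=CCOc1cc(OC)c(Br)c(Cl)c1 | intermediate
5 | 4-bromo-3-chloro-5-methoxy-2-(prop-2-enyl)phenol | C=CCc1c(O)cc(OC)c(Br)c1Cl | intermediate
6 | 2-bromo-3-chloro-1-methoxy-4-(prop-2-enyl)-5-(prop-2-enyloxy)benzene | C=CCOc1cc(OC)c(Br)c(Cl)c1CC=C | intermediate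
7 | 4-bromo-3-chloro-5-methoxy-2,6-di(prop-2-enyl)phenol | C=CCc1c(O)c(CC=C)c(OC)c(Br)c1Cl | intermediate
8 | [4-bromo-3-chloro-5-methoxy-2,6-di(prop-2-enyl)phenoxy](tert-butyl)dimethylsilane | C=CCc1c(O[Si](C)(C)C(C)(C)C)c(CC=C)c(OC)c(Br)c1Cl | intermediate
9 | [4-bromo-3-chloro-5-methoxy-2,6-bis(3-methylbut-2-enyl)phenoxy](tert-butyl)dimethylsilane | COc1c(Br)c(Cl)c(CC=C(C)C)c(O[Si](C)(C)C(C)(C)C)c1CC=C(C)C | intermediate
10 | 4-(2-bromoethyl)phenol | Oc1ccc(CCBr)cc1 | starting material
11 | [4-(2-bromoethyl)phenoxy](tert-butyl)dimethylsilane | CC(C)(C)[Si](C)(C)Oc1ccc(CCBr)cc1 | intermediate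
12 | {2-[4-(tert-butyldimethylsilyloxy)phenyl]ethyl}magnesium bromide | CC(C)(C)[Si](C)(C)Oc1ccc(CC[Mg]Br)cc1 | intermediate
13 | [4-(tert-butyldimethylsilyloxy)-2-chloro-6-methoxy-3,5-bis(3-methylbut-2-enyl)phenyl]lithium | [Li]c1c(OC)c(CC=C(C)C)c(O[Si](C)(C)C(C)(C)C)c(CC=C(C)C)c1Cl | intermediate (not isolated)
14 | 5-(tert-butyldimethylsilyloxy)-3-methoxy-4,6-bis(3-methylbut-2-enyl)-1,2-didehydrobenzene (aryne; the triple bond joins the former C–Br and C–Cl carbons) | COC1=C(CC=C(C)C)C(O[Si](C)(C)C(C)(C)C)=C(CC=C(C)C)C#C1 | intermediate (not isolated)
15 | bromo{4-(tert-butyldimethylsilyloxy)-2-methoxy-3,5-bis(3-methylbut-2-enyl)-6-{2-[4-(tert-butyldimethylsilyloxy)phenyl]ethyl}phenyl}magnesium | Br[Mg]c1c(OC)c(CC=C(C)C)c(O[Si](C)(C)C(C)(C)C)c(CC=C(C)C)c1CCc1ccc(O[Si](C)(C)C(C)(C)C)cc1 | intermediate (not isolated)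
16 | 4-(tert-butyldimethylsilyloxy)-2-methoxy-3,5-bis(3-methylbut-2-enyl)-6-{2-[4-(tert-butyldimethylsilyloxy)phenyl]ethyl}benzoic acid | COc1c(CC=C(C)C)c(O[Si](C)(C)C(C)(C)C)c(CC=C(C)C)c(CCc2ccc(O[Si](C)(C)C(C)(C)C)cc2)c1C(=O)O | intermediate
17 | 4-hydroxy-6-[2-(4-hydroxyphenyl)ethyl]-2-methoxy-3,5-bis(3-methylbut-2-enyl)benzoic acid | COc1c(CC=C(C)C)c(O)c(CC=C(C)C)c(CCc2ccc(O)cc2)c1C(=O)O | target

## Step count and risk

Total step count: 11. Longest linear sequence: 9 steps (steps 1–7, 10 and 11); steps 8 and 9 form the side branch.

**Step 10 (key step).**
- What may go wrong: addition of 12 at C1 instead of C6, or hydride transfer from the β-CH2 of 12 to the aryne (net reduction). Both arise because C6 is screened by the C5 prenyl group. Chloride loss may also be slow once lithium has exchanged for magnesium, so that the aryl metal is merely protonated on quench.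
- Fallback (from 9, returning at 16): bromine–lithium exchange on 9 at −78 °C and immediate CO2 quench without warming should give 4-(tert-butyldimethylsilyloxy)-2-chloro-6-methoxy-3,5-bis(3-methylbut-2-enyl)benzoic acid F1. Hydroboration of tert-butyl(4-ethenylphenoxy)dimethylsilane F2 with 9-BBN-H gives 9-{2-[4-(tert-butyldimethylsilyloxy)phenyl]ethyl}-9-borabicyclo[3.3.1]nonane F3. B-alkyl Suzuki–Miyaura coupling of F3 at the C6–Cl of F1 (Pd(OAc)2, SPhos, K3PO4, THF/H2O, 65 °C) should give 16. The two bonds are then made separately, and the C6 bond by palladium-catalysed coupling instead of aryne addition.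

**Step 7.**
- What may go wrong: incomplete conversion of the second allyl group, or ruthenium-hydride-mediated migration of the double bond into conjugation with ring A, giving inseparable olefin mixtures.
- Fallback (from 8, returning at 9): Lemieux–Johnson cleavage (OsO4 cat., NaIO4, 2,6-lutidine, dioxane/H2O) should give 2,2'-[5-bromo-4-chloro-6-methoxy-2-(tert-butyldimethylsilyloxy)-1,3-phenylene]diacetaldehyde F4. Double Wittig olefination with the ylide from isopropyltriphenylphosphonium iodide and n-BuLi (THF, −78 °C to rt) then builds both prenyl groups and gives 9.

**Step 1.**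
- What may go wrong: partial borylation next to the methoxy group, or protodeboronation before oxidation, lowering regiochemical purity and conversion.
- Fallback (returning at 3): electrophilic bromination of 3-chloro-5-methoxyphenol F5 with NBS in MeCN at −20 °C, para to the hydroxyl group, with chromatographic removal of ortho-brominated isomers, gives 3.

**Step 9.**
- What may go wrong: Wurtz-type homocoupling and β-elimination to the styrene during magnesium insertion, which lowers the titre of 12.
- Fallback (from 11, returning at 12): Finkelstein exchange (NaI, acetone) gives tert-butyl[4-(2-iodoethyl)phenoxy]dimethylsilane F6. Iodine–lithium exchange with t-BuLi (2 equiv, Et2O, −78 °C) and transmetalation with MgBr2·OEt2 then gives 12 without a metal surface.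

## Further compounds

F1 | step 10 | 4-(tert-butyldimethylsilyloxy)-2-chloro-6-methoxy-3,5-bis(3-methylbut-2-enyl)benzoic acid | COc1c(C(=O)O)c(Cl)c(CC=C(C)C)c(O[Si](C)(C)C(C)(C)C)c1CC=C(C)C
F2 | step 10 | tert-butyl(4-ethenylphenoxy)dimethylsilane | C=Cc1ccc(O[Si](C)(C)C(C)(C)C)cc1
F3 | step 10 | 9-{2-[4-(tert-butyldimethylsilyloxy)phenyl]ethyl}-9-borabicyclo[3.3.1]nonane | CC(C)(C)[Si](C)(C)Oc1ccc(CCB2C3CCCC2CCC3)cc1
F4 | step 7 | 2,2'-[5-bromo-4-chloro-6-methoxy-2-(tert-butyldimethylsilyloxy)-1,3-phenylene]diacetaldehyde | COc1c(Br)c(Cl)c(CC=O)c(O[Si](C)(C)C(C)(C)C)c1CC=O
F5 | step 1 | 3-chloro-5-methoxyphenol | COc1cc(O)cc(Cl)c1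
F6 | step 9 | tert-butyl[4-(2-iodoethyl)phenoxy]dimethylsilane | CC(C)(C)[Si](C)(C)Oc1ccc(CCI)cc1
A1 | alternative 1 | 2,10-dimethylundeca-2,9-dien-6-one | CC(C)=CCCC(=O)CCC=C(C)C
A2 | alternative 1 | diallyl 2-{3-[4-(tert-butyldimethylsilyloxy)phenyl]propylidene}propanedioate | C=CCOC(=O)C(=CCCc1ccc(O[Si](C)(C)C(C)(C)C)cc1)C(=O)OCC=C
A3 | alternative 1 | allyl 2,4-dioxo-3,5-bis(3-methylbut-2-enyl)-6-{2-[4-(tert-butyldimethylsilyloxy)phenyl]ethyl}cyclohexane-1-carboxylate (mixture of diastereomers and enol forms) | C=CCOC(=O)C1C(CCc2ccc(O[Si](C)(C)C(C)(C)C)cc2)C(CC=C(C)C)C(=O)C(CC=C(C)C)C1=O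
A4 | alternative 2 | 2,2-dimethyl-6-{1,3-bis(3-methylbut-2-enyl)-2,4-dioxo-6-[4-(tert-butyldimethylsilyloxy)phenyl]hexyl}-4H-1,3-dioxin-4-one | CC1(C)OC(=O)C=C(O1)C(CC=C(C)C)C(=O)C(CC=C(C)C)C(=O)CCc1ccc(O[Si](C)(C)C(C)(C)C)cc1
A5 | alternative 2 | 7-hydroxy-2,2-dimethyl-6,8-bis(3-methylbut-2-enyl)-5-{2-[4-(tert-butyldimethylsilyloxy)phenyl]ethyl}-4H-1,3-benzodioxin-4-one | CC1(C)Oc2c(CC=C(C)C)c(O)c(CC=C(C)C)c(CCc3ccc(O[Si](C)(C)C(C)(C)C)cc3)c2C(=O)O1
A6 | alternative 3 | methyl 4-methoxy-3-(3-methylbut-2-enyl)-2-oxo-6-{2-[4-(tert-butyldimethylsilyloxy)phenyl]ethyl}-2H-pyran-5-carboxylate | COC(=O)c1c(CCc2ccc(O[Si](C)(C)C(C)(C)C)cc2)oc(=O)c(CC=C(C)C)c1OC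
A7 | alternative 3 | triisopropyl[(5-methylhex-4-en-1-yn-1-yl)oxy]silane | CC(C)=CCC#CO[Si](C(C)C)(C(C)C)C(C)C
A8 | alternative 3 | methyl 2-methoxy-3,5-bis(3-methylbut-2-enyl)-4-(triisopropylsilyloxy)-6-{2-[4-(tert-butyldimethylsilyloxy)phenyl]ethyl}benzoate | COc1c(CC=C(C)C)c(O[Si](C(C)C)(C(C)C)C(C)C)c(CC=C(C)C)c(CCc2ccc(O[Si](C)(C)C(C)(C)C)cc2)c1C(=O)OC
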